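**Retrosynthetic overview**

1. The last C–C bond made is C4–ring D (the dodecanoylphloroglucinol), by Friedel–Crafts attack on a flavan-4-yl cation anti to the C2 aryl group (2,4-trans). C4 therefore carries a temporary ethoxy group, a C–O bond that is not in the target.
2. Key disconnection: ring C is cut at C2–C3 and C4–C4a into an O-aryl oxocarbenium ion (C4a=C8a–O1=C2, a cationic 2-oxadiene) and ethyl vinyl ether (C3=C4). One catalytic asymmetric formal [4+2] annulation (oxa-Povarov) closes ring C and sets C2.
3. Enabling feature: C4a of ring A is ortho to O1 and para to the C7 oxygen, so the arene of the O1=C2 oxocarbenium ion is the nucleophilic end of the oxadiene. The 4-oxyphenyl ring B on C2 stabilises the cation, and C4, benzylic to the ortho/para-dioxygenated ring A, lets the ethoxy group be ionised later.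
4. The oxocarbenium precursor is an α-acetoxy ether made from the aryl ester of the two purchased arenes.
5. Ring order: rings A, B and D are bought; ring C is the only ring formed (step 3).

Key step: step 3

Remark: the sense of induction of the chiral acid in step 3 cannot be predicted with confidence; whichever catalyst enantiomer gives the (2S)-product is used.

**Step 1**
Reactants: 1 3-(benzyloxy)phenol; 2 4-(benzyloxy)benzoyl chloride
Product: 3 3-(benzyloxy)phenyl 4-(benzyloxy)benzoate
Conditions: Et3N (1.5 equiv), DMAP (5 mol %), CH2Cl2, 0 °C to rt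
Reagents that add atoms: none
Why: DMAP-catalysed O-acylation of a phenol by an acid chloride should give the aryl ester cleanly; no stereocenter is formed.

**Step 2**
Reactants: 3 3-(benzyloxy)phenyl 4-(benzyloxy)benzoate
Product: 5 [3-(benzyloxy)phenoxy][4-(benzyloxy)phenyl]methyl acetate (racemic), via aluminium hemiacetal 4 (not isolated)
Conditions: iBu2AlH (1.2 equiv), CH2Cl2, −78 °C; then pyridine (3 equiv), DMAP (2 equiv), Ac2O (6 equiv), −78 °C to 0 °C; aqueous potassium sodium tartrate; filtration through Et3N-deactivated silica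
Reagents that add atoms: acetic anhydride, CC(=O)OC(C)=O; diisobutylaluminium hydride, CC(C)C[AlH]CC(C)C (gives only the hydride to 5; its aluminium is found only in intermediate 4)
Why: Hydride addition to the ester at −78 °C should give a tetrahedral aluminium hemiacetal that is acetylated in situ (reductive acetylation of an ester to an α-acetoxy ether); the new acetal carbon is racemic and becomes planar in step 3.

**Step 3**
Reactants: 5 [3-(benzyloxy)phenoxy][4-(benzyloxy)phenyl]methyl acetate; 6 ethyl vinyl ether
Product: 9 (2S)-7-(benzyloxy)-2-[4-(benzyloxy)phenyl]-4-ethoxy-3,4-dihydro-2H-chromene (both C4 epimers; cis expected to prevail), via aryl oxocarbenium ion 7 (not isolated), via alkoxycarbenium ion 8 (not isolated)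
Conditions: 3,3′-bis(2,4,6-triisopropylphenyl)-1,1′-binaphthyl-2,2′-diyl N-triflylphosphoramide (C51H57F3NO5PS, 5 mol %; the enantiomer found in a two-run screen to give (2S)-9), 6 (2 equiv), 4 Å molecular sieves, toluene, −78 °C, slow addition of 5; Et3N quench
Reagents that add atoms: none
Why: Proposed new method: the chiral acid ionises the acetoxy group of 5 (acetate and not aryloxide leaves, because an acyloxycarbenium ion is not viable) to give the O-aryl oxocarbenium ion 7 as a contact ion pair with the chiral phosphoramide anion; the CH2 terminus of 6 adds to C2 on the face left open by the anion (Mukaiyama–Prins-type addition) to give 8, whose C4 is captured by the ring A carbon ortho to O1 and para to the benzyloxy group, and loss of the proton returns the catalyst. The closest known reaction types are the SnCl4-promoted [4+2] annulation of aryl oxocarbenium ions with alkenes (oxa-Povarov reaction), the phosphoric-acid-catalysed asymmetric Povarov reaction of N-aryl imines with vinyl ethers, and asymmetric counteranion-directed additions to oxocarbenium ions. Ring C closes as a six-membered ring by electrophilic aromatic substitution, 6-exo-trig with respect to the C4=O+ bond, overall a formal inverse-electron-demand hetero-Diels–Alder reaction of the 2-oxadiene C4a=C8a–O1=C2. C2 is set by the chiral counteranion in the C2–C3 bond-forming event (catalyst control), while C4 should form mainly cis to the C2 aryl group through a chair-like closure, which is of no consequence because C4 becomes planar in step 5. The step needs ring closure para to the 7-benzyloxy group, which the hindered position between the two oxygens of ring A disfavours, and mono-addition of 6, which the intramolecular arene trap and the low standing concentration of the cation should secure.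

**Step 4**
Reactants: 10 phloroglucinol; 11 dodecanoyl chloride
Product: 12 1-(2,4,6-trihydroxyphenyl)dodecan-1-one
Conditions: AlCl3 (4 equiv), CH2Cl2–PhNO2 (1:1), 0 °C to rt; aqueous HCl work-up
Reagents that add atoms: none
Why: Friedel–Crafts C-acylation of the symmetrical, highly activated phloroglucinol should stop at the mono-ketone because the chelated acyl group deactivates the ring; no stereocenter is formed.

**Step 5**
Reactants: 9 (2S)-7-(benzyloxy)-2-[4-(benzyloxy)phenyl]-4-ethoxy-3,4-dihydro-2H-chromene; 12 1-(2,4,6-trihydroxyphenyl)dodecan-1-one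
Product: 14 1-{3-[(2S,4R)-7-(benzyloxy)-2-[4-(benzyloxy)phenyl]-3,4-dihydro-2H-chromen-4-yl]-2,4,6-trihydroxyphenyl}dodecan-1-one, via flavan-4-yl cation 13 (not isolated)
Conditions: 12 (3 equiv), BF3·OEt2 (20 mol %), CH2Cl2–THF (5:1), −40 °C to −10 °C; Et3N quench; chromatography to remove the minor cis isomer
Reagents that add atoms: none
Why: BF3 ionises the C4–OEt bond of either epimer to the flavan-4-yl cation 13 (stabilised by O1 and the para 7-benzyloxy group), and a free ring carbon of 12 (the two are equivalent) should attack it in a Friedel–Crafts alkylation along the pseudo-axial trajectory anti to the equatorial C2 aryl group of the half-chair cation, giving the 2,4-trans (4R) isomer, while the O1–C2 bond is not ionised at this temperature and C2 is retained.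

**Step 6**
Reactants: 14 1-{3-[(2S,4R)-7-(benzyloxy)-2-[4-(benzyloxy)phenyl]-3,4-dihydro-2H-chromen-4-yl]-2,4,6-trihydroxyphenyl}dodecan-1-one
Product: 15 (+)-myristinin A
Conditions: H2 (1 atm), 10% Pd/C, EtOAc–MeOH (1:1), rt
Reagents that add atoms: none
Why: Hydrogenolysis of the two benzyl aryl ethers (O-debenzylation) should be faster than cleavage of the cyclic benzylic O1–C2 ether, and the hydrogen-bonded aryl ketone should not be reduced, so both stereocenters stay untouched.

**Compound list**

1 | 3-(benzyloxy)phenol | Oc1cccc(OCc2ccccc2)c1 | starting material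
2 | 4-(benzyloxy)benzoyl chloride | O=C(Cl)c1ccc(OCc2ccccc2)cc1 | starting material
3 | 3-(benzyloxy)phenyl 4-(benzyloxy)benzoate | O=C(Oc1cccc(OCc2ccccc2)c1)c1ccc(OCc2ccccc2)cc1 | intermediate
4 | {[3-(benzyloxy)phenoxy][4-(benzyloxy)phenyl]methoxy}bis(2-methylpropyl)alane (racemic, not isolated) | CC(C)C[Al](CC(C)C)OC(Oc1cccc(OCc2ccccc2)c1)c1ccc(OCc2ccccc2)cc1 | intermediate
5 | [3-(benzyloxy)phenoxy][4-(benzyloxy)phenyl]methyl acetate (racemic) | CC(=O)OC(Oc1cccc(OCc2ccccc2)c1)c1ccc(OCc2ccccc2)cc1 | intermediate
6 | ethyl vinyl ether | C=COCC | starting material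
7 | [4-(benzyloxy)benzylidene][3-(benzyloxy)phenyl]oxonium, ion pair with the catalyst anion (not isolated) | C(=[O+]c1cccc(OCc2ccccc2)c1)c1ccc(OCc2ccccc2)cc1 | intermediate
8 | {(3S)-3-[3-(benzyloxy)phenoxy]-3-[4-(benzyloxy)phenyl]propylidene}(ethyl)oxonium (not isolated) | CC[O+]=CC[C@@H](c1ccc(OCc2ccccc2)cc1)Oc1cccc(OCc2ccccc2)c1 | intermediate
9 | (2S)-7-(benzyloxy)-2-[4-(benzyloxy)phenyl]-4-ethoxy-3,4-dihydro-2H-chromene (C4 epimers, mainly (2S,4S)-cis) | CCOC1C[C@@H](c2ccc(OCc3ccccc3)cc2)Oc2cc(OCc3ccccc3)ccc21 | intermediate
10 | phloroglucinol (benzene-1,3,5-triol) | Oc1cc(O)cc(O)c1 | starting material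
11 | dodecanoyl chloride | CCCCCCCCCCCC(=O)Cl | starting material
12 | 1-(2,4,6-trihydroxyphenyl)dodecan-1-one | CCCCCCCCCCCC(=O)c1c(O)cc(O)cc1O | intermediate
13 | (2S)-7-(benzyloxy)-2-[4-(benzyloxy)phenyl]-3,4-dihydro-2H-chromen-4-ylium (not isolated) | [CH+]1C[C@@H](c2ccc(OCc3ccccc3)cc2)Oc2cc(OCc3ccccc3)ccc21 | intermediate
14 | 1-{3-[(2S,4R)-7-(benzyloxy)-2-[4-(benzyloxy)phenyl]-3,4-dihydro-2H-chromen-4-yl]-2,4,6-trihydroxyphenyl}dodecan-1-one | CCCCCCCCCCCC(=O)c1c(O)cc(O)c([C@@H]2C[C@@H](c3ccc(OCc4ccccc4)cc3)Oc3cc(OCc4ccccc4)ccc32)c1O | intermediate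
15 | (+)-myristinin A, 1-{2,4,6-trihydroxy-3-[(2S,4R)-7-hydroxy-2-(4-hydroxyphenyl)-3,4-dihydro-2H-chromen-4-yl]phenyl}dodecan-1-one | CCCCCCCCCCCC(=O)c1c(O)cc(O)c([C@@H]2C[C@@H](c3ccc(O)cc3)Oc3cc(O)ccc32)c1O | target

**Step count and risks**

Total step count: 6. Longest linear sequence: 5 steps (1, 2, 3, 5, 6); step 4 is a one-step side branch.

Steps most likely to fail:

1. Step 3. The ion pair has no hydrogen-bond anchor, so facial discrimination at C2 may be poor. The vinyl ether may also undergo cationic chain growth, ring A of a second molecule may attack the oxocarbenium ion, and the 4-ethoxy group of the product may re-ionise. Fallback with known chemistry, setting out from 5 and coming back at 14: 5 and 6 are annulated without asymmetric induction (SnCl4, 1 equiv, CH2Cl2, −78 °C, the established Lewis-acid version of this annulation) to give racemic 7-(benzyloxy)-2-[4-(benzyloxy)phenyl]-4-ethoxy-3,4-dihydro-2H-chromene F1. F1 is arylated with 12 exactly as in step 5 to give the racemic 2,4-trans ketone F2. F2 is resolved by preparative chromatography on a chiral stationary phase (amylose tris(3,5-dimethylphenylcarbamate)) into 14 and its (2R,4S) enantiomer F3, which is set aside.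

2. Step 5. Configuration at C2 may erode through reversible opening of the O1–C2 bond under acid, facial selectivity at C4 may be incomplete, the trans product may equilibrate to cis by reversible cleavage of the C4–aryl bond, 12 may be alkylated twice, and the cation may self-condense through ring A of a second flavan. Fallback, setting out from 12 and coming back at 15: 12 is per-benzylated (BnBr, K2CO3, DMF, 60 °C) to 1-[2,4,6-tris(benzyloxy)phenyl]dodecan-1-one F4, a non-acidic nucleophile that is fully soluble in CH2Cl2. F4 (3 equiv) and 9 are coupled under strictly aprotic low-temperature conditions (Me3SiOTf, 20 mol %, CH2Cl2, −78 °C), as used for benzyl-protected flavan-4-yl electrophiles, to give the penta-O-benzyl ether F5 of the target. Hydrogenolysis of F5 under the conditions of step 6 gives 15.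

3. Step 2. The aluminium hemiacetal may collapse with loss of the aryloxide before it is acetylated, followed by over-reduction. Fallback, setting out from 1 and coming back at 5: commercial 4-(benzyloxy)benzaldehyde and acetyl chloride (cat. ZnCl2, CH2Cl2, 0 °C) give chloro[4-(benzyloxy)phenyl]methyl acetate F6, used crude. The sodium salt of 1 (NaH, THF, −40 °C to 0 °C) is O-alkylated with F6, the known acyloxyalkylation of phenols with α-chloroalkyl esters, to give 5.

**Further compounds**

F1 | step 3 | racemic 7-(benzyloxy)-2-[4-(benzyloxy)phenyl]-4-ethoxy-3,4-dihydro-2H-chromene (all stereoisomers) | CCOC1CC(c2ccc(OCc3ccccc3)cc2)Oc2cc(OCc3ccccc3)ccc21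
F2 | step 3 | racemic 2,4-trans 1-{3-[7-(benzyloxy)-2-[4-(benzyloxy)phenyl]-3,4-dihydro-2H-chromen-4-yl]-2,4,6-trihydroxyphenyl}dodecan-1-one (1:1 mixture of 14 and its enantiomer) | CCCCCCCCCCCC(=O)c1c(O)cc(O)c([C@@H]2C[C@@H](c3ccc(OCc4ccccc4)cc3)Oc3cc(OCc4ccccc4)ccc32)c1O.CCCCCCCCCCCC(=O)c1c(O)cc(O)c([C@H]2C[C@H](c3ccc(OCc4ccccc4)cc3)Oc3cc(OCc4ccccc4)ccc32)c1O
F3 | step 3 | 1-{3-[(2R,4S)-7-(benzyloxy)-2-[4-(benzyloxy)phenyl]-3,4-dihydro-2H-chromen-4-yl]-2,4,6-trihydroxyphenyl}dodecan-1-one | CCCCCCCCCCCC(=O)c1c(O)cc(O)c([C@H]2C[C@H](c3ccc(OCc4ccccc4)cc3)Oc3cc(OCc4ccccc4)ccc32)c1O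
F4 | step 5 | 1-[2,4,6-tris(benzyloxy)phenyl]dodecan-1-one | CCCCCCCCCCCC(=O)c1c(OCc2ccccc2)cc(OCc2ccccc2)cc1OCc1ccccc1
F5 | step 5 | 1-{2,4,6-tris(benzyloxy)-3-[(2S,4R)-7-(benzyloxy)-2-[4-(benzyloxy)phenyl]-3,4-dihydro-2H-chromen-4-yl]phenyl}dodecan-1-one | CCCCCCCCCCCC(=O)c1c(OCc2ccccc2)cc(OCc2ccccc2)c([C@@H]2C[C@@H](c3ccc(OCc4ccccc4)cc3)Oc3cc(OCc4ccccc4)ccc32)c1OCc1ccccc1
F6 | step 2 | chloro[4-(benzyloxy)phenyl]methyl acetate (racemic) | CC(=O)OC(Cl)c1ccc(OCc2ccccc2)cc1
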